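**Retrosynthetic overview**
- Target ⇒ syn-aldol methyl ketone that already carries the isovalerate on O2' (C1' benzylic, C2' ester-bearing, C3' tertiary carbinol); the C3'–CH3 bond comes from a chemoselective methyl-titanium addition.
- syn-Aldol ketone ⇒ 6-formyl-7-methoxycoumarin + acetonyl isovalerate; an amino-acid (primary-amine enamine) aldol forms C1'–C2' and sets both stereocentres, with the ester position fixed by construction.
- Aldehyde ⇒ 6-bromo-7-methoxycoumarin (Pd formylation) ⇒ 5-bromo-2-hydroxy-4-methoxybenzaldehyde + stabilised ylide (Wittig/lactonisation); donor ⇒ hydroxyacetone + isovaleryl chloride.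
- Ring order: the benzene ring is bought; the pyranone ring is the only ring formed (step 1).

Assumption: 1, 2, 7, 8, H-D-Thr(tBu)-OH and MeTi(OiPr)3 solution are taken as commercial; catalyst-bound species (Pd intermediates, enamines) and metal alkoxides that are only protonated on work-up are not numbered.

**Step 1**
Reactants: 1 5-bromo-2-hydroxy-4-methoxybenzaldehyde; 2 ethyl (triphenylphosphoranylidene)acetate
Product: 5 6-bromo-7-methoxy-2H-chromen-2-one, via ethyl (E)-3-(5-bromo-2-hydroxy-4-methoxyphenyl)prop-2-enoate 3 (not isolated), via ethyl (Z)-3-(5-bromo-2-hydroxy-4-methoxyphenyl)prop-2-enoate 4 (not isolated)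
Conditions: PhNEt2, reflux (ca. 215 °C), 4 h
Reagents that add atoms: none
Why: Wittig olefination gives the hydroxycinnamate, which equilibrates E/Z at this temperature and is drained by lactonisation of the Z isomer to the coumarin (Wittig/lactonisation coumarin synthesis); no stereocentre is involved.

**Step 2**
Reactants: 5 6-bromo-7-methoxy-2H-chromen-2-one
Product: 6 7-methoxy-2-oxo-2H-chromene-6-carbaldehyde
Conditions: Pd(OAc)2 (1 mol%), BuPAd2 (3 mol%), TMEDA (1 equiv), CO/H2 (1:1, 5 bar), PhMe, 100 °C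
Reagents that add atoms: carbon monoxide, [C-]#[O+]
Why: Oxidative addition into C–Br, CO insertion and hydrogenolysis of the aroyl-Pd species give the aldehyde (Pd-catalysed reductive carbonylation of an aryl bromide); the lactone and OMe are inert.

**Step 3**
Reactants: 7 hydroxyacetone (1-hydroxypropan-2-one); 8 3-methylbutanoyl chloride (isovaleryl chloride)
Product: 9 2-oxopropyl 3-methylbutanoate (acetonyl isovalerate)
Conditions: pyridine, DMAP (cat.), CH2Cl2, 0 °C → rt
Reagents that add atoms: none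
Why: DMAP-catalysed O-acylation of the primary alcohol by the acid chloride (nucleophilic acyl substitution).

**Step 4**
Reactants: 6 7-methoxy-2-oxo-2H-chromene-6-carbaldehyde; 9 2-oxopropyl 3-methylbutanoate
Product: 10 (1R,2S)-1-hydroxy-1-(7-methoxy-2-oxo-2H-chromen-6-yl)-3-oxobutan-2-yl 3-methylbutanoate
Conditions: H-D-Thr(tBu)-OH (O-tert-butyl-D-threonine, 20 mol%), ketone donor in fourfold excess, NMP, 0 °C, 96 h
Reagents that add atoms: none
Why: Proposed new method: a primary-amine enamine syn-aldol with an α-acyloxy ketone donor — the catalyst NH2 should condense with 9 to the more substituted, oxygen-bearing (Z)-enamine (α-CH acidified by the acyloxy group, Z geometry held by an N–H···O=C hydrogen bond to the isovalerate and by A(1,3) strain), and the catalyst CO2H delivers the aldehyde in a closed hydrogen-bonded transition state, so that the D-catalyst attacks the si face of 6 (1'R) and the Z-enamine gives the syn adduct (2'S), with the ester kept on the donor oxygen because no alkoxide is generated and the addition being fully atom-economic (all atoms of 6 and 9 end up in 10); the closest known reaction is the O-tert-butyl-threonine-catalysed syn-aldol of hydroxyacetone and O-silyl hydroxyacetones with aryl aldehydes, not yet shown for acyloxy ketones, and the D-catalyst is chosen by analogy with the sense of induction in that series.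

**Step 5**
Reactants: 10 (1R,2S)-1-hydroxy-1-(7-methoxy-2-oxo-2H-chromen-6-yl)-3-oxobutan-2-yl 3-methylbutanoate
Product: 11 (1R,2S)-1,3-dihydroxy-1-(7-methoxy-2-oxo-2H-chromen-6-yl)-3-methylbutan-2-yl 3-methylbutanoate
Conditions: MeTi(OiPr)3 (1.0 M in THF, 3 equiv), THF, −40 → 0 °C; aq. NH4Cl
Reagents that add atoms: methyltitanium triisopropoxide, C[Ti](OC(C)C)(OC(C)C)OC(C)C
Why: Ligand exchange anchors the benzylic OH on titanium and the methyl is transferred to the activated α-acyloxy ketone (chemoselective organotitanium 1,2-addition); this non-basic reagent leaves the isovalerate, the coumarin lactone and its enoate alone, creates no new stereocentre (two identical methyls) and does not epimerise C1'/C2'.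

**Compound list**
1 | 5-bromo-2-hydroxy-4-methoxybenzaldehyde | COc1cc(O)c(C=O)cc1Br | starting material
2 | ethyl (triphenylphosphoranylidene)acetate | CCOC(=O)C=P(c1ccccc1)(c1ccccc1)c1ccccc1 | starting material
3 | ethyl (E)-3-(5-bromo-2-hydroxy-4-methoxyphenyl)prop-2-enoate | CCOC(=O)/C=C/c1cc(Br)c(OC)cc1O | intermediate
4 | ethyl (Z)-3-(5-bromo-2-hydroxy-4-methoxyphenyl)prop-2-enoate | CCOC(=O)/C=C\c1cc(Br)c(OC)cc1O | intermediate
5 | 6-bromo-7-methoxy-2H-chromen-2-one | COc1cc2oc(=O)ccc2cc1Br | intermediate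
6 | 7-methoxy-2-oxo-2H-chromene-6-carbaldehyde | COc1cc2oc(=O)ccc2cc1C=O | intermediate
7 | hydroxyacetone (1-hydroxypropan-2-one) | CC(=O)CO | starting material
8 | 3-methylbutanoyl chloride | CC(C)CC(=O)Cl | starting material
9 | 2-oxopropyl 3-methylbutanoate | CC(C)CC(=O)OCC(C)=O | intermediate
10 | (1R,2S)-1-hydroxy-1-(7-methoxy-2-oxo-2H-chromen-6-yl)-3-oxobutan-2-yl 3-methylbutanoate | COc1cc2oc(=O)ccc2cc1[C@@H](O)[C@H](OC(=O)CC(C)C)C(C)=O | intermediate
11 | (1R,2S)-1,3-dihydroxy-1-(7-methoxy-2-oxo-2H-chromen-6-yl)-3-methylbutan-2-yl 3-methylbutanoate | COc1cc2oc(=O)ccc2cc1[C@@H](O)[C@H](OC(=O)CC(C)C)C(C)(C)O | target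

**Totals and risks**
Total steps: 5. Longest linear sequence: 4 (steps 1, 2, 4, 5).

Step 4 (proposed new step). The acetonyl ester may acylate the catalyst amine (O→N transfer), the ester may migrate to the new benzylic OH, or the enamine may form on the methyl side. The fallback uses known chemistry, sets out from 6 and comes back at 10. The established O-tert-butyl-threonine syn-aldol of 6 with commercial 1-[(tert-butyldimethylsilyl)oxy]propan-2-one (H-D-Thr(tBu)-OH 20 mol%, NMP, 0 °C) gives (3S,4R)-3-[(tert-butyldimethylsilyl)oxy]-4-hydroxy-4-(7-methoxy-2-oxo-2H-chromen-6-yl)butan-2-one F1. The benzylic OH is protected with 4-methoxybenzyl trichloroacetimidate (cat. La(OTf)3, PhMe) to give (3S,4R)-3-[(tert-butyldimethylsilyl)oxy]-4-[(4-methoxybenzyl)oxy]-4-(7-methoxy-2-oxo-2H-chromen-6-yl)butan-2-one F2. HF·pyridine in THF removes the silyl group to give (3S,4R)-3-hydroxy-4-[(4-methoxybenzyl)oxy]-4-(7-methoxy-2-oxo-2H-chromen-6-yl)butan-2-one F3. Acylation with 8 (pyridine, DMAP) gives (1R,2S)-1-[(4-methoxybenzyl)oxy]-1-(7-methoxy-2-oxo-2H-chromen-6-yl)-3-oxobutan-2-yl 3-methylbutanoate F4. DDQ in CH2Cl2/pH 7 buffer then removes the PMB group and delivers 10, with the ester position fixed by the protecting-group order.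

Step 5. MeTi(OiPr)3 may be too sluggish, or the titanium alkoxide may trigger O2'→O1' acyl migration or retro-aldol. The fallback sets out from 10 and comes back at 11. The benzylic OH is capped with TESOTf/2,6-lutidine (CH2Cl2, −78 °C) to give (1R,2S)-1-(7-methoxy-2-oxo-2H-chromen-6-yl)-3-oxo-1-[(triethylsilyl)oxy]butan-2-yl 3-methylbutanoate F5. With no free OH to ionise or migrate onto, the stronger but still non-basic MeTiCl3 (CH2Cl2, −78 → −30 °C) adds to the ketone to give (1R,2S)-3-hydroxy-1-(7-methoxy-2-oxo-2H-chromen-6-yl)-3-methyl-1-[(triethylsilyl)oxy]butan-2-yl 3-methylbutanoate F6. HF·pyridine in THF then gives 11.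

Step 2. Pd–H may partly reduce the coumarin C3=C4 bond or hydrodebrominate 5 under syngas. The fallback sets out from 5 and comes back at 6. Suzuki–Miyaura vinylation (potassium vinyltrifluoroborate, PdCl2(dppf), Et3N, n-PrOH, 90 °C) gives 6-ethenyl-7-methoxy-2H-chromen-2-one F7. Lemieux–Johnson cleavage (OsO4 cat., NaIO4, 2,6-lutidine, dioxane/H2O) of the terminal vinyl group, which reacts far faster than the electron-poor endocyclic enoate, then gives 6.

**Further compounds**
F1 | step 4 | (3S,4R)-3-[(tert-butyldimethylsilyl)oxy]-4-hydroxy-4-(7-methoxy-2-oxo-2H-chromen-6-yl)butan-2-one | COc1cc2oc(=O)ccc2cc1[C@@H](O)[C@H](O[Si](C)(C)C(C)(C)C)C(C)=O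
F2 | step 4 | (3S,4R)-3-[(tert-butyldimethylsilyl)oxy]-4-[(4-methoxybenzyl)oxy]-4-(7-methoxy-2-oxo-2H-chromen-6-yl)butan-2-one | COc1cc2oc(=O)ccc2cc1[C@@H](OCc1ccc(OC)cc1)[C@H](O[Si](C)(C)C(C)(C)C)C(C)=O
F3 | step 4 | (3S,4R)-3-hydroxy-4-[(4-methoxybenzyl)oxy]-4-(7-methoxy-2-oxo-2H-chromen-6-yl)butan-2-one | COc1cc2oc(=O)ccc2cc1[C@@H](OCc1ccc(OC)cc1)[C@H](O)C(C)=O
F4 | step 4 | (1R,2S)-1-[(4-methoxybenzyl)oxy]-1-(7-methoxy-2-oxo-2H-chromen-6-yl)-3-oxobutan-2-yl 3-methylbutanoate | COc1cc2oc(=O)ccc2cc1[C@@H](OCc1ccc(OC)cc1)[C@H](OC(=O)CC(C)C)C(C)=O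
F5 | step 5 | (1R,2S)-1-(7-methoxy-2-oxo-2H-chromen-6-yl)-3-oxo-1-[(triethylsilyl)oxy]butan-2-yl 3-methylbutanoate | COc1cc2oc(=O)ccc2cc1[C@@H](O[Si](CC)(CC)CC)[C@H](OC(=O)CC(C)C)C(C)=O
F6 | step 5 | (1R,2S)-3-hydroxy-1-(7-methoxy-2-oxo-2H-chromen-6-yl)-3-methyl-1-[(triethylsilyl)oxy]butan-2-yl 3-methylbutanoate | COc1cc2oc(=O)ccc2cc1[C@@H](O[Si](CC)(CC)CC)[C@H](OC(=O)CC(C)C)C(C)(C)O
F7 | step 2 | 6-ethenyl-7-methoxy-2H-chromen-2-one | COc1cc2oc(=O)ccc2cc1C=C
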